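## The problem

Compound 24 (CNP0127096.1) holds seven stereocentres in four rings built around a 2-oxabicyclo[2.2.2]octan-3-one. The bridgeheads C12 and C16 are joined by the lactone bridge C13(=O14)–O15, by C22–C21 and by C27(OH)–C26. A 3,6-dihydro-2H-pyran (O11, C12, C22, C23=C24, C10) is fused on the C12–C22 edge, a cyclopentanol (C16, C17, C18, C20, C21) on the C16–C21 edge, and C10 carries an (E)-non-1-enyl chain. C12 is the hard atom: it is a fully substituted bridgehead bearing the ether oxygen, the lactone carbonyl and the carbinol carbon C27. The stereocentres can be set in a chain. C18 can set C21 across the five-membered ring. C21 can set its neighbour C22 and, through a suprafacial ring formation, C10, and it also steers a nucleophile onto C16. C12 is then forced by the bridge, and C27 is left on a rigid cage where only approach control operates. Several groups are fragile: the C10–O11 ether is allylic on both sides and ionises with acid, the C27 carbinol is an aldol relative to C13 and can undergo retro-aldol cleavage with base, β-oxygenated cyclopentanones eliminate, and C21 epimerises whenever it is α to a free carbonyl. The feature that invites one ring-forming step is the pyran itself. O11–C10–C24=C23–C22–C12 is the adduct of a carbonyl unit O11=C12, which already carries its carboxyl carbon C13, and an E,E-diene C22=C23–C24=C10. The cis hydrogens on C10 and C22 are what a suprafacial oxo-Diels–Alder addition would leave.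

## Retrosynthesis

**C27–H and O19–Si.** 24 is traced to its silyl ether 23 and then to ketone 22 by removing the hydrogen on C27. Setting C27 by reduction is preferred to setting it in a ring-closing aldol. A metal enolate closing onto a C27 aldehyde would hold the aldehyde oxygen in the pocket between O11 and the enolate oxygen, which puts the hydroxyl syn to C13, whereas 24 has it anti. 22 has one stereocentre fewer. The forward step asks only that hydride enter from the open sector beside the flat lactone bridge.

**C12–C27.** Cutting this bond of 22 opens the carbocycle and leaves lactone 20, where C12 is a methine and C27 an N-methoxy-N-methylamide. The neighbouring cut, C16–C26, would need a closure trans to C22 on the cyclopentane before the lactone exists. Cutting the lactone instead would remove the ring that later forces the configuration of C12. The forward Claisen-type acylation must enolise C12 selectively and must not expel the β-acyloxy group. An amide was chosen because its α-hydrogens are far less acidic than the lactone's and its tetrahedral adduct does not revert.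

**C16–C26 and O15–C13.** 20 is opened at the lactone C–O bond and at the bond from C16 to its two-carbon arm. This gives ketone 17 and N-methoxy-N-methylacetamide 18, and one unmasking step further back, ketal 16. Both bonds can form in one operation, because the alkoxide born at C16 lies next to the C13 ester. Placing this after the pyran exists means the nucleophile meets a ketone with a very large α-substituent, so attack anti to it, and with it the cis lactone, is favoured. The forward step must prefer the ketone to the ester and must not eliminate the C18 silyloxy group.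

**O11–C10 and C12–C22.** Both pyran bonds of 16 are cut at once, to triene 14 and ethyl glyoxylate 15. No other pair of ring bonds has a pericyclic counterpart, and a stepwise etherification at C10 would have to control a centre that ionises readily. The gain is one ring and three stereocentres from a substrate that carries only the two ring stereocentres. The forward reaction has to choose the right diene of the triene, the right orientation, the endo mode and the diene face anti to C16.

**C22=C23 and C10=C24.** 14 is cut at C22=C23 into tetrazolyl sulfone 10 and dienal 13 (Julia–Kocienski), and 13 at C10=C24 into (E)-dec-2-enal 11 and ylide 12 (Wittig). The sulfone is put on the ring fragment so that C21 is never α to an aldehyde. The alternative polarity would need a four-step dienyl sulfone and an epimerisable formyl ketal. The forward olefination must give the E alkene.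

**Functional groups on the ring fragment.** 10 goes back through silyl ether 9 and sulfide 8 to diol ketal 7, and 7 to keto diol 4. Only the primary hydroxyl of 7 is to be displaced, and the ketal must be made without enolising C16.

**C21–H and C21–C22.** 4 comes from enone 3 by adding hydrogen to the face that carries the C18 hydroxyl. 3 comes from (S)-4-hydroxycyclopent-2-en-1-one 1 and formaldehyde 2 by α-hydroxymethylation. A sterically controlled hydrogenation of a silyl ether would give the cis isomer, so the free hydroxyl is kept as the directing group.

## Roads not taken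

**Alternative 1:** The cut is made twice at C12, through O11–C12 and C12–C27. This leaves a lactone with a diazo group on C12 and a separate, enantiopure C1–C10 allylic alcohol that already holds C24 and C25. In the forward direction Rh2(OAc)4 would generate the carbenoid at C12 and the C10 hydroxyl would add to it. The oxonium ylide or its enol would then be trapped by the C27 aldehyde on C16, closing the carbocycle and giving A1. Ring-closing metathesis between the vinyl on C22 and the isopropenyl on C10 would then lead to 23.
- Merits: the quaternary centre is built with both new bonds in one operation, the union of the halves is late and convergent, and there is no question of cycloaddition orientation.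
- Weak points: a carbenoid flanked by C22–H can undergo 1,2-hydride shift to the C12=C22 alkene. The tethered aldehyde oxygen can capture the carbenoid before an external alcohol does. C10 must be made as a single enantiomer on its own, since nothing in the lactone directs it. The metathesis has a second six-membered option through C8=C9 with loss of non-1-ene, and a 1,2-disubstituted alkene is usually the better partner.
- Comparison: in convergence and in the direct construction of C12 this road is better. The chosen plan sets against it a pyran closure in which C10 and C22 arise together under the control of C21. It also needs no diazo group beside an aldehyde and no metathesis that must choose between two alkenes.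

**Alternative 2:** Here C21–C22 is cut. C16 is installed first as a tertiary vinyl carbinol on a cyclopentenone and its oxygen is acylated with the C13–C12–C22–C23 chain. The aldehyde end of that tether is condensed with α,α-diphenylprolinol trimethylsilyl ether (enantiomer chosen for A2). The enamine adds through C22 to the enone carbon C21 and the six-membered lactone closes, giving A2.
- Merits: the reaction is catalytic and metal-free, intramolecular Michael additions of this kind are well established, and the cis fusion follows from the short tether. The lactone, C16 with its two-carbon handle and the C12 oxygen are in place early, so steps 10 and 11 of the chosen plan have no counterpart.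
- Weak points: the tether aldehyde carries the C12 alkoxy group β to the carbonyl and α to the ester, so enamine formation invites loss of the alkoxide or epimerisation. A2 is also far from 24. C10, C24, C25, the nonenyl chain, the pyran with its doubly allylic ether, the C18 carbinol and the C12–C27 bond all remain. C10 would have to be set in an etherification at a centre that ionises easily.
- Comparison: the chosen plan needs extra steps for what A2 has from the start. In return it sets C10 and C22 in the same step as the pyran and takes C18 from the starting material.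

**Alternative 3:** The cut is C12–C22 within a [3,3] frame. The precursor is a 1,4-dioxan-2-one in which O11, C10, C24 and the ester oxygen on C24 lie in the ring and the alkene C23=C22 hangs from C24. LiN(iPr)2 and Me3SiCl give the silyl ketene acetal, which rearranges through a boat transition state. This forms C12–C22, releases the carboxylate from C24 and contracts the ring to the dihydropyran acid A3.
- Merits: the reaction type is reliable and the ketene acetal geometry is fixed by the ring. C12 emerges directly as the quaternary centre with C27 attached, chirality is transferred from C10 and C24, and there is no orientation or ene-versus-cycloaddition question. From A3, halolactonisation onto the exocyclic alkene and a C26–C27 closure could finish the cage.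
- Weak points: the substrate must already hold C10, a tertiary C24 ester whose stereocentre is sacrificed, and a defined alkene geometry, so nearly as much stereochemical information is invested as is gained. That tertiary allylic ester is prone to ionisation, and the fragment syntheses are clearly longer.
- Comparison: on stereochemical certainty at C12 and C22 this road is superior. The chosen plan answers with brevity: the pyran and three stereocentres come from two simple partners in one step, and C12 is corrected later by the bridge.

Key step: step 9

Remark: locants C1 to O28 are those of the skeleton of 24 (heptyl C1–C7, C8=C9, C10, O11, C12, C13(=O14)O15, C16, C17, C18(O19), C20, C21, C22, C23=C24(C25), C26, C27(O28)) and are used for all intermediates.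

Remark: the (R,R)-ligand is assumed to be the enantiomer whose copper chelate exposes the glyoxylate face leading to 12R, the usual sense for additions to glyoxylate with tert-butyl bis(oxazoline) ligands.

## Route

Step 1
Reactants: 1 (S)-4-hydroxycyclopent-2-en-1-one; 2 formaldehyde
Product: 3 (S)-4-hydroxy-2-(hydroxymethyl)cyclopent-2-en-1-one
Conditions: 37% aq. 2 (1.5 equiv), imidazole (0.2 equiv), THF–H2O, rt
Reagents that add atoms: none
Why: Morita–Baylis–Hillman reaction: imidazole adds reversibly to the enone β-carbon (C20), the enolate attacks formaldehyde through C21, and loss of imidazole restores the enone. C18 is not involved and the free hydroxyl is tolerated in the aqueous medium.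

Step 2
Reactants: 3 (S)-4-hydroxy-2-(hydroxymethyl)cyclopent-2-en-1-one
Product: 4 (2S,4R)-4-hydroxy-2-(hydroxymethyl)cyclopentan-1-one
Conditions: [Ir(cod)(PCy3)(py)]PF6 (5 mol %), H2 (1 atm), CH2Cl2, 0 °C → rt
Reagents that add atoms: none
Why: Hydroxyl-directed homogeneous hydrogenation: the cationic iridium centre binds the C18 hydroxyl and delivers H2 to the alkene face that carries it. The new C21–H is therefore cis to the hydroxyl and the hydroxymethyl group trans (2S,4R), and the neutral medium spares the two β-hydroxy ketone units.

Step 3
Reactants: 4 (2S,4R)-4-hydroxy-2-(hydroxymethyl)cyclopentan-1-one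
Product: 7 (6S,8R)-6-(hydroxymethyl)-1,4-dioxaspiro[4.4]nonan-8-ol, via keto bis(trimethylsilyl) ether 5 (not isolated), via ketal bis(trimethylsilyl) ether 6 (not isolated)
Conditions: Me3SiCl, imidazole, CH2Cl2, 0 °C; then (Me3SiOCH2)2, Me3SiOTf (5 mol %), −78 → −30 °C; then K2CO3, MeOH, 0 °C
Reagents that add atoms: 1,2-bis(trimethylsilyloxy)ethane, C[Si](C)(C)OCCO[Si](C)(C)C
Why: Aprotic ketalisation with the bis-silyl ether of ethylene glycol under silyl triflate catalysis at low temperature, run on the transient bis(trimethylsilyl) ether. It avoids enolisation of C16, so C21 is not epimerised and neither β-oxygen is eliminated; methanolysis then frees only the two hydroxyls.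

Step 4
Reactants: 7 (6S,8R)-6-(hydroxymethyl)-1,4-dioxaspiro[4.4]nonan-8-ol
Product: 8 (6R,8R)-6-{[(1-phenyl-1H-tetrazol-5-yl)sulfanyl]methyl}-1,4-dioxaspiro[4.4]nonan-8-ol
Conditions: 1-phenyl-1H-tetrazole-5-thiol (1.1 equiv), PPh3, iPrO2CN=NCO2iPr, THF, 0 °C
Reagents that add atoms: 1-phenyl-1H-tetrazole-5-thiol, Sc1nnnn1-c1ccccc1
Why: Mitsunobu thioetherification: the primary hydroxyl is activated and displaced much faster than the ring carbinol, so the thiol enters only at C22. No stereocentre is touched; the descriptor at C21 changes only because sulfur raises the priority of C22.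

Step 5
Reactants: 8 (6R,8R)-6-{[(1-phenyl-1H-tetrazol-5-yl)sulfanyl]methyl}-1,4-dioxaspiro[4.4]nonan-8-ol
Product: 9 5-({[(6R,8R)-8-(tert-butyldimethylsilyloxy)-1,4-dioxaspiro[4.4]nonan-6-yl]methyl}sulfanyl)-1-phenyl-1H-tetrazole
Conditions: tBuMe2SiCl, imidazole, DMF, rt
Reagents that add atoms: tert-butyl(chloro)dimethylsilane, CC(C)(C)[Si](C)(C)Cl
Why: Standard silylation of the remaining secondary alcohol; sulfide and ketal are inert.

Step 6
Reactants: 9 5-({[(6R,8R)-8-(tert-butyldimethylsilyloxy)-1,4-dioxaspiro[4.4]nonan-6-yl]methyl}sulfanyl)-1-phenyl-1H-tetrazole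
Product: 10 5-({[(6R,8R)-8-(tert-butyldimethylsilyloxy)-1,4-dioxaspiro[4.4]nonan-6-yl]methyl}sulfonyl)-1-phenyl-1H-tetrazole
Conditions: (NH4)6Mo7O24·4H2O (10 mol %), 30% H2O2, EtOH, 0 °C → rt
Reagents that add atoms: hydrogen peroxide, OO
Why: Molybdate-catalysed peroxide oxidation of the sulfide to the sulfone under nearly neutral conditions that spare the dioxolane and the silyl ether; no alkene is present yet.

Step 7
Reactants: 11 (E)-dec-2-enal; 12 2-(triphenyl-λ5-phosphanylidene)propanal
Product: 13 (2E,4E)-2-methyldodeca-2,4-dienal
Conditions: 12 (1.05 equiv), toluene, 80 °C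
Reagents that add atoms: none
Why: Wittig reaction with a formyl-stabilised ylide gives the E trisubstituted enal. The α-branched dienal is less electrophilic than 11, so a single homologation is expected.

Step 8
Reactants: 10 5-({[(6R,8R)-8-(tert-butyldimethylsilyloxy)-1,4-dioxaspiro[4.4]nonan-6-yl]methyl}sulfonyl)-1-phenyl-1H-tetrazole; 13 (2E,4E)-2-methyldodeca-2,4-dienal
Product: 14 tert-butyldimethyl{[(6S,8R)-6-[(1E,3E,5E)-3-methyltrideca-1,3,5-trien-1-yl]-1,4-dioxaspiro[4.4]nonan-8-yl]oxy}silane
Conditions: KN(SiMe3)2, DME, −78 °C; then 13; −78 °C → rt
Reagents that add atoms: none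
Why: Julia–Kocienski olefination: the potassium salt of the tetrazolyl sulfone adds to the enal, and Smiles rearrangement with loss of SO2 and the tetrazolone gives the E C22=C23 bond. In this polarity C21 never stands next to a carbonyl and cannot epimerise.

Step 9
Reactants: 14 tert-butyldimethyl{[(6S,8R)-6-[(1E,3E,5E)-3-methyltrideca-1,3,5-trien-1-yl]-1,4-dioxaspiro[4.4]nonan-8-yl]oxy}silane; 15 ethyl glyoxylate
Product: 16 ethyl (2R,3R,6R)-3-[(6S,8R)-8-(tert-butyldimethylsilyloxy)-1,4-dioxaspiro[4.4]nonan-6-yl]-5-methyl-6-[(E)-non-1-en-1-yl]-3,6-dihydro-2H-pyran-2-carboxylate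
Conditions: 15 (3 equiv, freshly distilled), Cu(OTf)2 (10 mol %), 2,2'-isopropylidenebis[(4R)-4-tert-butyl-2-oxazoline] (11 mol %), CH2Cl2, −40 → 0 °C
Reagents that add atoms: none
Why: Glyoxylate chelates divalent copper through its aldehyde and ester oxygens, and the activated carbonyl carbon bonds to the triene terminus C22 while its oxygen closes on C10 in one concerted but asynchronous normal-demand oxo-Diels–Alder event. The closest known reaction type is the copper–bis(oxazoline)-catalysed hetero-Diels–Alder reaction of glyoxylate esters with conjugated dienes such as cyclohexa-1,3-diene and 2,3-dimethylbutadiene. The pyran closes by suprafacial [4+2] addition on the s-cis C22=C23–C24=C10 diene; the other diene, C24=C10–C9=C8, cannot become s-cis because the methyl C25 would point inwards. The carbonyl carbon should go to C22 because the terminus of a triene carries the largest HOMO coefficient and the developing charge is then spread over C23, C10 and C8, the orientation usual for 1-vinyl dienes. The cis hydrogens on C22 and C10 follow from suprafacial addition to the E,E-diene, and their absolute sense from the diene face: with H21 eclipsing the alkene, the glyoxylate adds anti to the ketal carbon C16, which gives 22R and 10R. C12 is set by the endo placement of the ester, which puts it cis to C21 and C9, and by the ligand, whose (R,R) form is expected to favour 12R and so to act in concert with the substrate. The step needs diene-site, orientational, endo and facial selectivity and must outrun the carbonyl-ene reaction at the C24 methyl group. Because C12 is made planar again and fixed by the bridge in step 12, any exo adduct should still be usable.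

Step 10
Reactants: 16 ethyl (2R,3R,6R)-3-[(6S,8R)-8-(tert-butyldimethylsilyloxy)-1,4-dioxaspiro[4.4]nonan-6-yl]-5-methyl-6-[(E)-non-1-en-1-yl]-3,6-dihydro-2H-pyran-2-carboxylate
Product: 17 ethyl (2R,3R,6R)-3-[(1S,4R)-4-(tert-butyldimethylsilyloxy)-2-oxocyclopentyl]-5-methyl-6-[(E)-non-1-en-1-yl]-3,6-dihydro-2H-pyran-2-carboxylate
Conditions: pyridinium p-toluenesulfonate (0.2 equiv), acetone–H2O (10:1), 50 °C
Reagents that add atoms: water, O
Why: Mild acid-catalysed ketal hydrolysis and exchange into acetone; the secondary silyl ether and the ester survive this weak acid. The ester on C12 makes O11 a poor base, so the doubly allylic C10–O11 bond should not ionise, and a short contact time limits enolisation towards C21.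

Step 11
Reactants: 17 ethyl (2R,3R,6R)-3-[(1S,4R)-4-(tert-butyldimethylsilyloxy)-2-oxocyclopentyl]-5-methyl-6-[(E)-non-1-en-1-yl]-3,6-dihydro-2H-pyran-2-carboxylate; 18 N-methoxy-N-methylacetamide
Product: 20 tricyclic lactone amide (10R,12R,16R,18R,21S,22R) in which O15 on C16 has closed the δ-lactone onto C13 and C16 carries CH2C(O)N(OMe)Me, via hydroxy ester amide 19 (not isolated)
Conditions: 18 (2.0 equiv), LiN(iPr)2 (2.0 equiv), THF, −78 °C; then 17; −78 → −20 °C; aq. NH4Cl
Reagents that add atoms: none
Why: Aldol-type addition of the lithium amide enolate to the ketone occurs anti to the bulky C21 substituent and places O15 cis to C22 (16R). The tertiary alkoxide then attacks the C13 ester and closes the cis-fused δ-lactone with loss of ethoxide, a closure the C16 epimer can hardly undergo. The amide α-hydrogens are too weakly acidic for the new β-acyloxy group to be eliminated.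

Step 12
Reactants: 20 tricyclic lactone amide (10R,12R,16R,18R,21S,22R)
Product: 22 tetracyclic keto lactone (10R,12S,16R,18R,21S,22R) having the full skeleton of 24 with C27 as ketone and C18 as silyl ether, via lithium hemiaminal alkoxide 21 (not isolated)
Conditions: LiN(SiMe3)2 (1.5 equiv), THF, −78 → −20 °C; aq. NH4Cl
Reagents that add atoms: none
Why: Intramolecular Claisen (Dieckmann-type) acylation of a lactone enolate by an N-methoxy-N-methylamide. The silylamide removes only the lactone α-hydrogen at C12, and the enolate carbon can reach C27 only on the lactone face that carries C26, so the new bridge fixes C12 as S whatever its configuration in 20. The chelated tetrahedral adduct 21 resists retro-Claisen cleavage and releases the ketone on work-up.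

Step 13
Reactants: 22 tetracyclic keto lactone (10R,12S,16R,18R,21S,22R)
Product: 23 18-O-(tert-butyldimethylsilyl) ether of 24 (10R,12S,16S,18R,21S,22R,27R; the 16S label comes only from the priority of the silyl group)
Conditions: LiAlH(OtBu)3, THF, −78 → −20 °C
Reagents that add atoms: none
Why: Approach-controlled hydride reduction of a rigid bicyclo[2.2.2]octanone. The sector between the C26–C27 bridge and the flat lactone bridge is empty, whereas the other is screened by H21 and H22 and by the silyl ether below, so the bulky hydride should enter beside the lactone and leave the hydroxyl anti to C13 (27R). The reagent reduces ketones much faster than lactones and its alkoxide is too hindered for retro-Claisen attack.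

Step 14
Reactants: 23 18-O-(tert-butyldimethylsilyl) ether of 24
Product: 24 CNP0127096.1 (10R,12S,16R,18R,21S,22R,27R)
Conditions: HF·pyridine, pyridine, THF, 0 °C → rt
Reagents that add atoms: none
Why: Fluoride-mediated desilylation in a pyridine-buffered medium, which avoids both base-induced retro-aldol cleavage of the β-hydroxy lactone and acid ionisation of the allylic ether.

## Compound list

1 | (S)-4-hydroxycyclopent-2-en-1-one | O=C1C=C[C@@H](O)C1 | starting material
2 | formaldehyde | C=O | starting material
3 | (S)-4-hydroxy-2-(hydroxymethyl)cyclopent-2-en-1-one | O=C1C(CO)=C[C@@H](O)C1 | intermediate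
4 | (2S,4R)-4-hydroxy-2-(hydroxymethyl)cyclopentan-1-one | O=C1C[C@H](O)C[C@H]1CO | intermediate
5 | (2S,4R)-4-(trimethylsilyloxy)-2-[(trimethylsilyloxy)methyl]cyclopentan-1-one | O=C1C[C@H](O[Si](C)(C)C)C[C@H]1CO[Si](C)(C)C | intermediate (not isolated)
6 | (6S,8R)-8-(trimethylsilyloxy)-6-[(trimethylsilyloxy)methyl]-1,4-dioxaspiro[4.4]nonane | C[Si](C)(C)OC[C@@H]1C[C@@H](O[Si](C)(C)C)CC12OCCO2 | intermediate (not isolated)
7 | (6S,8R)-6-(hydroxymethyl)-1,4-dioxaspiro[4.4]nonan-8-ol | OC[C@@H]1C[C@@H](O)CC12OCCO2 | intermediate
8 | (6R,8R)-6-{[(1-phenyl-1H-tetrazol-5-yl)sulfanyl]methyl}-1,4-dioxaspiro[4.4]nonan-8-ol | c1ccccc1-n1nnnc1SC[C@@H]1C[C@@H](O)CC12OCCO2 | intermediate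
9 | 5-({[(6R,8R)-8-(tert-butyldimethylsilyloxy)-1,4-dioxaspiro[4.4]nonan-6-yl]methyl}sulfanyl)-1-phenyl-1H-tetrazole | c1ccccc1-n1nnnc1SC[C@@H]1C[C@@H](O[Si](C)(C)C(C)(C)C)CC12OCCO2 | intermediate
10 | 5-({[(6R,8R)-8-(tert-butyldimethylsilyloxy)-1,4-dioxaspiro[4.4]nonan-6-yl]methyl}sulfonyl)-1-phenyl-1H-tetrazole | O=S(=O)(C[C@@H]1C[C@@H](O[Si](C)(C)C(C)(C)C)CC12OCCO2)c1nnnn1-c1ccccc1 | intermediate
11 | (E)-dec-2-enal | CCCCCCC/C=C/C=O | starting material
12 | 2-(triphenyl-λ5-phosphanylidene)propanal | CC(C=O)=P(c1ccccc1)(c1ccccc1)c1ccccc1 | starting material
13 | (2E,4E)-2-methyldodeca-2,4-dienal | CCCCCCC/C=C/C=C(\C)C=O | intermediate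
14 | tert-butyldimethyl{[(6S,8R)-6-[(1E,3E,5E)-3-methyltrideca-1,3,5-trien-1-yl]-1,4-dioxaspiro[4.4]nonan-8-yl]oxy}silane | CCCCCCC/C=C/C=C(\C)/C=C/[C@@H]1C[C@@H](O[Si](C)(C)C(C)(C)C)CC12OCCO2 | intermediate
15 | ethyl glyoxylate | CCOC(=O)C=O | starting material
16 | ethyl (2R,3R,6R)-3-[(6S,8R)-8-(tert-butyldimethylsilyloxy)-1,4-dioxaspiro[4.4]nonan-6-yl]-5-methyl-6-[(E)-non-1-en-1-yl]-3,6-dihydro-2H-pyran-2-carboxylate | CCCCCCC/C=C/[C@H]1O[C@@H](C(=O)OCC)[C@H](C=C1C)[C@@H]2C[C@@H](O[Si](C)(C)C(C)(C)C)CC23OCCO3 | intermediate
17 | ethyl (2R,3R,6R)-3-[(1S,4R)-4-(tert-butyldimethylsilyloxy)-2-oxocyclopentyl]-5-methyl-6-[(E)-non-1-en-1-yl]-3,6-dihydro-2H-pyran-2-carboxylate | CCCCCCC/C=C/[C@H]1O[C@@H](C(=O)OCC)[C@H](C=C1C)[C@@H]2C[C@@H](O[Si](C)(C)C(C)(C)C)CC2=O | intermediate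
18 | N-methoxy-N-methylacetamide | CC(=O)N(C)OC | starting material
19 | ethyl (2R,3R,6R)-3-[(1S,2R,4R)-4-(tert-butyldimethylsilyloxy)-2-hydroxy-2-{2-[methoxy(methyl)amino]-2-oxoethyl}cyclopentyl]-5-methyl-6-[(E)-non-1-en-1-yl]-3,6-dihydro-2H-pyran-2-carboxylate (formed as its lithium alkoxide) | CCCCCCC/C=C/[C@H]1O[C@@H](C(=O)OCC)[C@H](C=C1C)[C@@H]2C[C@@H](O[Si](C)(C)C(C)(C)C)C[C@@]2(O)CC(=O)N(C)OC | intermediate (not isolated)
20 | tricyclic lactone amide (10R,12R,16R,18R,21S,22R): δ-lactone O15–C13 cis-fused to the dihydropyran at C12–C22 and to the cyclopentane at C16–C21; C16 bears CH2C(O)N(OMe)Me; C18 bears OSi(tBu)Me2 | CCCCCCC/C=C/[C@H]1O[C@H]2C(=O)O[C@@]3(CC(=O)N(C)OC)C[C@H](O[Si](C)(C)C(C)(C)C)C[C@H]3[C@H]2C=C1C | intermediate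
21 | lithium hemiaminal alkoxide at C27 of the closed cage (C27 configuration not defined) | CCCCCCC/C=C/[C@H]1O[C@@]23C(=O)O[C@]4(C[C@H](O[Si](C)(C)C(C)(C)C)C[C@H]4[C@H]2C=C1C)CC3(O[Li])N(C)OC | intermediate (not isolated)
22 | tetracyclic keto lactone (10R,12S,16R,18R,21S,22R): 2-oxabicyclo[2.2.2]octane-3,5-dione core with C27=O; C18 silyl ether | CCCCCCC/C=C/[C@H]1O[C@@]23C(=O)O[C@]4(C[C@H](O[Si](C)(C)C(C)(C)C)C[C@H]4[C@H]2C=C1C)CC3=O | intermediate
23 | 18-O-(tert-butyldimethylsilyl) ether of 24 (10R,12S,16S,18R,21S,22R,27R) | CCCCCCC/C=C/[C@H]1O[C@@]23C(=O)O[C@]4(C[C@H](O[Si](C)(C)C(C)(C)C)C[C@H]4[C@H]2C=C1C)C[C@H]3O | intermediate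
24 | CNP0127096.1 (10R,12S,16R,18R,21S,22R,27R) | CCCCCCC/C=C/[C@H]1O[C@@]23C(=O)O[C@]4(C[C@H](O)C[C@H]4[C@H]2C=C1C)C[C@H]3O | target

## Step count and risks

Total: 14 steps. Longest linear sequence: 13 steps from 1 to 24 (steps 1–6 and 8–14); step 7 is a one-step branch.

**Step 9 (key step).** The most likely failure is diversion of the strongly polarised, copper-bound glyoxylate into a carbonyl-ene reaction at the C24 methyl group or into attack at the remote terminus C8. The methyl group on C24 could also reverse the orientation, and a mismatch between ligand and C21 could erode face selectivity. As a fallback, 14 would be heated without catalyst with diethyl oxomalonate (toluene, 80 °C). This less polarised thermal oxo-Diels–Alder reaction runs under substrate control alone and would give diethyl (3R,6R)-3-[(6S,8R)-8-(tert-butyldimethylsilyloxy)-1,4-dioxaspiro[4.4]nonan-6-yl]-5-methyl-6-[(E)-non-1-en-1-yl]-3,6-dihydro-2H-pyran-2,2-dicarboxylate F1. Krapcho dealkoxycarbonylation of F1 (LiCl, wet DMSO, 130 °C) would return to 16 together with its C12 epimer, which is equally usable because C12 is made planar in step 12.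

**Step 12.** The hindered C12 enolate may fail to reach the amide carbonyl. It would then decay by a [2,3]-sigmatropic shift across the allylic O11–C10 ether or simply be reprotonated. As a fallback, the enolate of 20 would be intercepted at −78 °C with 2,2'-dipyridyl disulfide to give the C12 pyridin-2-ylsulfanyl lactone amide F2. Cp2Zr(H)Cl in THF would reduce its amide to the aldehyde F3. SmI2 (THF, −78 °C) would then cleave the C–S bond, and the trivalent samarium enolate would close onto the aldehyde in a Reformatsky-type aldol, giving the C27 carbinol F4, expected as the 27S epimer because samarium holds the aldehyde oxygen beside O11 and the enolate oxygen. Oxidation of F4 with the periodinane DMP would come back to the route at 22.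

**Step 11.** The strongly basic amide enolate may enolise the ketone instead of adding to it, which leads to loss of the β-silyloxy group or epimerisation at C21. The addition may also reverse before the lactone closes. As a fallback, 17 would be treated with CH2=CHMgBr and CeCl3 (THF, −78 → 0 °C), a far less basic reagent, to give the vinyl lactone F5 by addition and lactonisation in the same flask. Hydroboration of the terminal alkene with 9-BBN and oxidation with NaBO3·4H2O would give the primary alcohol F6. TEMPO with PhI(OAc)2 in aqueous acetonitrile would give the acid F7. Coupling with N,O-dimethylhydroxylamine hydrochloride (EDC·HCl, iPr2NEt, CH2Cl2) would come back to the route at 20.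

**Step 13.** Facial discrimination on the cage may be insufficient, or hydride may attack the lactone carbonyl. The fallback replaces substrate control by reagent control: a Corey–Bakshi–Shibata reduction of 22 with the (S)-methyl oxazaborolidine and catecholborane in toluene at −78 °C. This treats C12 as the large and C26 as the small substituent, should deliver 27R and returns to the route at 23; no new compound is made.

## Further compounds

F1 | step 9 | diethyl (3R,6R)-3-[(6S,8R)-8-(tert-butyldimethylsilyloxy)-1,4-dioxaspiro[4.4]nonan-6-yl]-5-methyl-6-[(E)-non-1-en-1-yl]-3,6-dihydro-2H-pyran-2,2-dicarboxylate | CCCCCCC/C=C/[C@H]1OC(C(=O)OCC)(C(=O)OCC)[C@H](C=C1C)[C@@H]2C[C@@H](O[Si](C)(C)C(C)(C)C)CC23OCCO3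
F2 | step 12 | 20 carrying a pyridin-2-ylsulfanyl group on C12 (C12 configuration not assigned; 10R,16R,18R,21S,22R) | CCCCCCC/C=C/[C@H]1OC2(Sc5ccccn5)C(=O)O[C@@]3(CC(=O)N(C)OC)C[C@H](O[Si](C)(C)C(C)(C)C)C[C@H]3[C@H]2C=C1C
F3 | step 12 | C12 pyridin-2-ylsulfanyl lactone with C16–CH2CHO (C12 configuration not assigned; 10R,16R,18R,21S,22R) | CCCCCCC/C=C/[C@H]1OC2(Sc5ccccn5)C(=O)O[C@@]3(CC=O)C[C@H](O[Si](C)(C)C(C)(C)C)C[C@H]3[C@H]2C=C1C
F4 | step 12 | C27 epimer of 23 (10R,12S,16S,18R,21S,22R,27S) | CCCCCCC/C=C/[C@H]1O[C@@]23C(=O)O[C@]4(C[C@H](O[Si](C)(C)C(C)(C)C)C[C@H]4[C@H]2C=C1C)C[C@@H]3O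
F5 | step 11 | tricyclic lactone with vinyl on C16 (10R,12R,16R,18R,21S,22R) | CCCCCCC/C=C/[C@H]1O[C@H]2C(=O)O[C@@]3(C=C)C[C@H](O[Si](C)(C)C(C)(C)C)C[C@H]3[C@H]2C=C1C
F6 | step 11 | tricyclic lactone with 2-hydroxyethyl on C16 (10R,12R,16S,18R,21S,22R; 16S by priority only) | CCCCCCC/C=C/[C@H]1O[C@H]2C(=O)O[C@@]3(CCO)C[C@H](O[Si](C)(C)C(C)(C)C)C[C@H]3[C@H]2C=C1C
F7 | step 11 | tricyclic lactone with carboxymethyl on C16 (10R,12R,16R,18R,21S,22R) | CCCCCCC/C=C/[C@H]1O[C@H]2C(=O)O[C@@]3(CC(=O)O)C[C@H](O[Si](C)(C)C(C)(C)C)C[C@H]3[C@H]2C=C1C
F0 | step 13 | none | none
A1 | alternative 1 | bridged lactone ether diene, 23 without the C23=C24 bond (vinyl on C22, isopropenyl on C10) | CCCCCCC/C=C/[C@H](C(C)=C)O[C@@]12C(=O)O[C@]3(C[C@H](O[Si](C)(C)C(C)(C)C)C[C@H]3[C@H]1C=C)C[C@H]2O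
A2 | alternative 2 | cis-fused cyclopentanone δ-lactone aldehyde with C12 p-methoxybenzyl ether and C16 vinyl | O=C[C@H]1[C@@H](OCc2ccc(OC)cc2)C(=O)O[C@@]3(C=C)CC(=O)C[C@@H]13
A3 | alternative 3 | 3,6-dihydro-2H-pyran-2-carboxylic acid with C12 bearing CH2O-p-methoxybenzyl and C16 as exocyclic methylene | CCCCCCC/C=C/[C@H]1O[C@@](COCc2ccc(OC)cc2)(C(=O)O)[C@@H]([C@@H]3C[C@@H](O[Si](C)(C)C(C)(C)C)CC3=C)C=C1C
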